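**Retrosynthetic overview**
- The C3 carbinol is made last by reagent-controlled reduction of a cross-conjugated dienone; the C8 angelate is put on just before, on the only free secondary alcohol.
- The ten-membered ring closes first and the cis-fused α-methylene lactone second, in the same flask: a 2-alkenyl-3-methylfuran is opened by singlet oxygen to a (Z)-4-oxo-enal, which is trapped by an intramolecular allylboration (C6–C7 bond).
- The open chain comes from a lactol-aldehyde whose two ends are told apart without extra protection: C1 by Takai iodoolefination and Negishi coupling, C7 by lactol Wittig and a second Negishi coupling.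
- The lactol-aldehyde comes from ozonolysis of a trans-cyclopentenediol mono-silyl ether; this five-membered ring is only a temporary tether.
- Key step: symmetric, aromatic 2,5-dimethylfuran is opened oxidatively to the symmetric (Z)-hex-3-ene-2,5-dione, which is desymmetrised by a catalytic enantioselective aldol to (S)-4-hydroxy-4-methylcyclopentenone (sets C10; C8 follows by directed reduction).

Assumption: 2-bromo-3-methylfuran, ethyl bromo(triphenylphosphoranylidene)acetate, angelic acid and 2-(iodomethyl)-4,4,5,5-tetramethyl-1,3,2-dioxaborolane are bought. Atom labels C1–C15 are germacrane numbering (C6 lactone carbinol, C8 angelate carbon, C10 tertiary carbinol); the target is 3S,6S,7R,8S,10S, 1E,4Z, with a cis-fused lactone.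

**Step 1**
Reactants: 1 2,5-dimethylfuran
Product: 4 (4S)-4-hydroxy-4-methylcyclopent-2-en-1-one, via furan endoperoxide 2 (not isolated), via (3Z)-hex-3-ene-2,5-dione 3 (not isolated)
Conditions: O2, hν, tetraphenylporphyrin (cat.), CH2Cl2, −78 °C; Me2S, −78 °C → rt; then 9-amino-9-deoxy-epi-quinidine or 9-amino-9-deoxy-epi-quinine (10 mol %, using the one that gives the S ketone), PhCO2H (20 mol %), toluene, 0 °C → rt
Reagents that add atoms: dioxygen, O=O
Why: Proposed new method: singlet-oxygen [4+2] addition to the furan and Me2S reduction of endoperoxide 2 are known and give the symmetric Z-enedione 3, whose enantiotopic carbonyl faces are then told apart by the chiral primary amine, which condenses with one ketone to a cross-conjugated dienamine while its protonated quinuclidine hydrogen-bonds the other carbonyl, so that the 5-enolexo aldol closes on one carbonyl face and sets the tertiary carbinol (C10, S) in a product that cannot dehydrate; the closest known reaction type is the cinchona-primary-amine-catalysed desymmetrising intramolecular aldolisation of achiral diketones, and the first run settles the choice between the two pseudo-enantiomeric amines.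

**Step 2**
Reactants: 4 (4S)-4-hydroxy-4-methylcyclopent-2-en-1-one
Product: 5 (1S,4S)-1-methylcyclopent-2-ene-1,4-diol (trans)
Conditions: Me4NBH(OAc)3 (4 eq), MeCN/AcOH (1:1), −30 °C
Reagents that add atoms: none
Why: Evans–Saksena hydroxyl-directed reduction, in which the tertiary alcohol exchanges onto boron and hands the hydride to the carbonyl carbon on its own face (1,2-reduction only), so the new C8 hydroxyl ends up trans to the C10 hydroxyl, that is the 1,3-anti (1S,4S) diol.

**Step 3**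
Reactants: 5 (1S,4S)-1-methylcyclopent-2-ene-1,4-diol
Product: 6 (1S,4S)-4-[(tert-butyldimethylsilyl)oxy]-1-methylcyclopent-2-en-1-ol
Conditions: TBSCl (1.1 eq), imidazole, DMF, 0 °C
Reagents that add atoms: tert-butyldimethylsilyl chloride, CC(C)(C)[Si](C)(C)Cl
Why: Chemoselective silylation of the secondary allylic alcohol, the tertiary alcohol being inert to TBSCl and imidazole, which blocks O8 for the later lactonisation and leaves O10 free to mask one aldehyde in the next step.

**Step 4**
Reactants: 6 (1S,4S)-4-[(tert-butyldimethylsilyl)oxy]-1-methylcyclopent-2-en-1-ol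
Product: 9 (2S,4S)-4-[(tert-butyldimethylsilyl)oxy]-5-hydroxy-2-methyloxolane-2-carbaldehyde (lactol, both anomers), via secondary ozonide 7 (not isolated), via silyloxy dialdehyde 8 (not isolated)
Conditions: O3, CH2Cl2, −78 °C; PPh3, −78 °C → rt
Reagents that add atoms: ozone, [O-][O+]=O
Why: Ozonolysis with reductive work-up cleaves the only C=C bond, the temporary C7=C1 tether, and the C7 aldehyde of dialdehyde 8 is trapped at once by the free tertiary hydroxyl as a five-membered lactol while the aldehyde on the quaternary carbon stays free, so the two ends are differentiated without a further protecting group and no stereocentre is touched.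

**Step 5**
Reactants: 9 (2S,4S)-4-[(tert-butyldimethylsilyl)oxy]-5-hydroxy-2-methyloxolane-2-carbaldehyde
Product: 10 (3S,5S)-3-[(tert-butyldimethylsilyl)oxy]-5-[(E)-2-iodoethenyl]-5-methyloxolan-2-ol
Conditions: CrCl2 (8 eq), CHI3 (2 eq), THF/1,4-dioxane (1:6), 0 °C → rt
Reagents that add atoms: iodoform, IC(I)I
Why: Takai iodoolefination with the chromium carbenoid from CHI3 converts the free aldehyde into the E-alkenyl iodide under neutral conditions that spare the lactol and the silyl ether, E selectivity being inherent to the reaction.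

**Step 6**
Reactants: 10 (3S,5S)-3-[(tert-butyldimethylsilyl)oxy]-5-[(E)-2-iodoethenyl]-5-methyloxolan-2-ol; 11 2-bromo-3-methylfuran
Product: 14 (3S,5S)-3-[(tert-butyldimethylsilyl)oxy]-5-methyl-5-[(E)-2-(3-methylfuran-2-yl)ethenyl]oxolan-2-ol, via (3-methylfuran-2-yl)lithium 12 (not isolated), via chloro(3-methylfuran-2-yl)zinc 13 (not isolated)
Conditions: 11, n-BuLi, THF, −78 °C; ZnCl2, −78 → 0 °C; then slow addition to 10, Pd(OAc)2 (5 mol %), SPhos (10 mol %), THF, rt
Reagents that add atoms: none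
Why: Negishi cross-coupling of the alkenyl iodide with the furylzinc reagent (bromine–lithium exchange, then transmetalation to zinc) proceeds with retention of the E geometry, and the mild arylzinc tolerates the lactol hydroxyl when added slowly.

**Step 7**
Reactants: 14 (3S,5S)-3-[(tert-butyldimethylsilyl)oxy]-5-methyl-5-[(E)-2-(3-methylfuran-2-yl)ethenyl]oxolan-2-ol; 15 ethyl bromo(triphenyl-λ5-phosphanylidene)acetate
Product: 16 ethyl (2Z,4S,6S,7E)-2-bromo-4-[(tert-butyldimethylsilyl)oxy]-6-hydroxy-6-methyl-8-(3-methylfuran-2-yl)octa-2,7-dienoate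
Conditions: toluene, 80 °C
Reagents that add atoms: none
Why: Wittig olefination of the lactol through its open hydroxy-aldehyde form with the stabilised bromo ylide is neutral, so the α-silyloxy centre does not epimerise, places the ester trans to C8 (2Z because of bromine) and liberates the tertiary C10 alcohol.

**Step 8**
Reactants: 16 ethyl (2Z,4S,6S,7E)-2-bromo-4-[(tert-butyldimethylsilyl)oxy]-6-hydroxy-6-methyl-8-(3-methylfuran-2-yl)octa-2,7-dienoate
Product: 17 ethyl (2E,4S,6S,7E)-4-[(tert-butyldimethylsilyl)oxy]-6-hydroxy-6-methyl-8-(3-methylfuran-2-yl)-2-[(4,4,5,5-tetramethyl-1,3,2-dioxaborolan-2-yl)methyl]octa-2,7-dienoate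
Conditions: ICH2Bpin, Zn dust, THF, rt; then 16, Pd(OAc)2 (5 mol %), SPhos (10 mol %), THF, rt
Reagents that add atoms: iodo[(4,4,5,5-tetramethyl-1,3,2-dioxaborolan-2-yl)methyl]zinc, I[Zn]CB1OC(C)(C)C(C)(C)O1, made in the flask from 2-(iodomethyl)-4,4,5,5-tetramethyl-1,3,2-dioxaborolane, ICB1OC(C)(C)C(C)(C)O1
Why: Negishi coupling of the activated α-bromo enoate with the Knochel-type boryl-methylzinc reagent replaces bromine by CH2Bpin with retention of the alkene geometry and gives a stable 2-(alkoxycarbonyl)allylboronate in which C8 is cis to the boron-bearing carbon.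

**Step 9**
Reactants: 17 ethyl (2E,4S,6S,7E)-4-[(tert-butyldimethylsilyl)oxy]-6-hydroxy-6-methyl-8-(3-methylfuran-2-yl)-2-[(4,4,5,5-tetramethyl-1,3,2-dioxaborolan-2-yl)methyl]octa-2,7-dienoate
Product: 21 (3aS,4S,6S,7E,10Z,11aS)-4-[(tert-butyldimethylsilyl)oxy]-6-hydroxy-6,10-dimethyl-3-methylidene-3a,4,5,6-tetrahydrocyclodeca[b]furan-2,9(3H,11aH)-dione, via furan endoperoxide 18 (not isolated), via (Z)-4-oxo-enal 19 (not isolated), via macrocyclic borate ester 20 (not isolated)
Conditions: O2, hν, tetraphenylporphyrin (cat.), CH2Cl2, −78 °C; Me2S, −78 → 0 °C; dilute to 1 mM, Sc(OTf)3 (1.5 eq), −40 → 0 °C; then p-TsOH·H2O (0.2 eq), rt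
Reagents that add atoms: dioxygen, O=O
Why: Proposed new method: photooxygenation of the furan and Me2S reduction (known) unveil the (Z)-4-oxo-enal 19 with the Z alkene inherited from the ring, and the aldehyde is then captured by Sc(OTf)3-accelerated intramolecular allylboration, which is aldehyde-selective (an attack on the C3 ketone would need an E alkene in a seven-membered ring) and runs through a chair transition state in which C8 cis to CH2B gives the syn adduct, hence the cis lactone, while allylic 1,3-strain keeps H8 in the alkene plane so that the tethered aldehyde reaches C7 only on the face that carries C9, which translates 8S into 7S and 6S, and acid finally closes the γ-lactone on O6 because O8 is silylated; the closest known reaction type is the Lewis-acid-catalysed addition of 2-alkoxycarbonyl allylboronates to aldehydes to give α-methylene-γ-butyrolactones, here run as a ring closure like the macrocyclic Barbier closures used for germacranolides.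

**Step 10**
Reactants: 21 (3aS,4S,6S,7E,10Z,11aS)-4-[(tert-butyldimethylsilyl)oxy]-6-hydroxy-6,10-dimethyl-3-methylidene-3a,4,5,6-tetrahydrocyclodeca[b]furan-2,9(3H,11aH)-dione
Product: 22 (3aR,4S,6S,7E,10Z,11aS)-4,6-dihydroxy-6,10-dimethyl-3-methylidene-3a,4,5,6-tetrahydrocyclodeca[b]furan-2,9(3H,11aH)-dione
Conditions: HF·pyridine, pyridine/THF, 0 °C → rt
Reagents that add atoms: none
Why: Desilylation with buffered HF·pyridine removes the secondary TBS ether without harming the α-methylene lactone, the dienone or the tertiary alcohol, and no stereocentre is involved.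

**Step 11**
Reactants: 22 (3aR,4S,6S,7E,10Z,11aS)-4,6-dihydroxy-6,10-dimethyl-3-methylidene-3a,4,5,6-tetrahydrocyclodeca[b]furan-2,9(3H,11aH)-dione; 23 angelic acid, (2Z)-2-methylbut-2-enoic acid
Product: 25 (3aR,4S,6S,7E,10Z,11aS)-6-hydroxy-6,10-dimethyl-3-methylidene-2,9-dioxo-2,3,3a,4,5,6,9,11a-octahydrocyclodeca[b]furan-4-yl (2Z)-2-methylbut-2-enoate, via mixed Yamaguchi anhydride 24 (not isolated)
Conditions: 23, 2,4,6-trichlorobenzoyl chloride, Et3N, toluene, rt; then 22, DMAP (0.2 eq), 0 °C → rt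
Reagents that add atoms: none
Why: Yamaguchi esterification through the mixed anhydride acylates the only secondary hydroxyl (C10–OH is tertiary and C3 is still a ketone) and is a standard way to introduce an angelate with little Z to E isomerisation.

**Step 12**
Reactants: 25 (3aR,4S,6S,7E,10Z,11aS)-6-hydroxy-6,10-dimethyl-3-methylidene-2,9-dioxo-2,3,3a,4,5,6,9,11a-octahydrocyclodeca[b]furan-4-yl (2Z)-2-methylbut-2-enoate
Product: 26 (3aR,4S,6S,7E,9S,10Z,11aS)-6,9-dihydroxy-6,10-dimethyl-3-methylidene-2-oxo-2,3,3a,4,5,6,9,11a-octahydrocyclodeca[b]furan-4-yl (2Z)-2-methylbut-2-enoate (target)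
Conditions: (R)-2-methyl-CBS-oxazaborolidine (0.5 eq), catecholborane (3 eq), toluene, −78 °C
Reagents that add atoms: none
Why: Corey–Bakshi–Shibata reduction, which is 1,2-selective for enones with catecholborane and leaves the lactone and the angelate alone: the (R)-oxazaborolidine binds the ketone with the α-methyl-branched Z-alkenyl arm (C4) as the large group and delivers hydride to the face that gives the 3S bis-allylic alcohol under reagent control.

**Compound list**
1 | 2,5-dimethylfuran | Cc1ccc(C)o1 | starting material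
2 | 1,4-dimethyl-2,3,7-trioxabicyclo[2.2.1]hept-5-ene (furan endoperoxide) | CC12OOC(C)(O1)C=C2 | intermediate
3 | (3Z)-hex-3-ene-2,5-dione | CC(=O)/C=C\C(C)=O | intermediate
4 | (4S)-4-hydroxy-4-methylcyclopent-2-en-1-one | O=C1C=C[C@@](C)(O)C1 | intermediate
5 | (1S,4S)-1-methylcyclopent-2-ene-1,4-diol | O[C@@H]1C=C[C@@](C)(O)C1 | intermediate
6 | (1S,4S)-4-[(tert-butyldimethylsilyl)oxy]-1-methylcyclopent-2-en-1-ol | CC(C)(C)[Si](C)(C)O[C@@H]1C=C[C@@](C)(O)C1 | intermediate
7 | (2S,4S)-2-[(tert-butyldimethylsilyl)oxy]-4-methyl-6,7,8-trioxabicyclo[3.2.1]octan-4-ol (secondary ozonide, bridgeheads unassigned) | CC(C)(C)[Si](C)(C)O[C@H]1C[C@](C)(O)C2OOC1O2 | intermediate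
8 | (2S,4S)-2-[(tert-butyldimethylsilyl)oxy]-4-hydroxy-4-methylpentanedial | O=C[C@@H](O[Si](C)(C)C(C)(C)C)C[C@](C)(O)C=O | intermediate
9 | (2S,4S)-4-[(tert-butyldimethylsilyl)oxy]-5-hydroxy-2-methyloxolane-2-carbaldehyde (anomer mixture) | O=C[C@]1(C)C[C@H](O[Si](C)(C)C(C)(C)C)C(O)O1 | intermediate
10 | (3S,5S)-3-[(tert-butyldimethylsilyl)oxy]-5-[(E)-2-iodoethenyl]-5-methyloxolan-2-ol | I/C=C/[C@]1(C)C[C@H](O[Si](C)(C)C(C)(C)C)C(O)O1 | intermediate
11 | 2-bromo-3-methylfuran | Cc1ccoc1Br | starting material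
12 | (3-methylfuran-2-yl)lithium | [Li]c1occc1C | intermediate
13 | chloro(3-methylfuran-2-yl)zinc | Cl[Zn]c1occc1C | intermediate
14 | (3S,5S)-3-[(tert-butyldimethylsilyl)oxy]-5-methyl-5-[(E)-2-(3-methylfuran-2-yl)ethenyl]oxolan-2-ol | Cc1ccoc1/C=C/[C@]2(C)C[C@H](O[Si](C)(C)C(C)(C)C)C(O)O2 | intermediate
15 | ethyl bromo(triphenyl-λ5-phosphanylidene)acetate | CCOC(=O)C(Br)=P(c1ccccc1)(c1ccccc1)c1ccccc1 | starting material
16 | ethyl (2Z,4S,6S,7E)-2-bromo-4-[(tert-butyldimethylsilyl)oxy]-6-hydroxy-6-methyl-8-(3-methylfuran-2-yl)octa-2,7-dienoate | Cc1ccoc1/C=C/[C@@](C)(O)C[C@H](O[Si](C)(C)C(C)(C)C)/C=C(\Br)C(=O)OCC | intermediate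
17 | ethyl (2E,4S,6S,7E)-4-[(tert-butyldimethylsilyl)oxy]-6-hydroxy-6-methyl-8-(3-methylfuran-2-yl)-2-[(4,4,5,5-tetramethyl-1,3,2-dioxaborolan-2-yl)methyl]octa-2,7-dienoate | Cc1ccoc1/C=C/[C@@](C)(O)C[C@H](O[Si](C)(C)C(C)(C)C)/C=C(\CB1OC(C)(C)C(C)(C)O1)C(=O)OCC | intermediate
18 | ethyl (2E,4S,6S,7E)-4-[(tert-butyldimethylsilyl)oxy]-6-hydroxy-6-methyl-8-(6-methyl-2,3,7-trioxabicyclo[2.2.1]hept-5-en-1-yl)-2-[(4,4,5,5-tetramethyl-1,3,2-dioxaborolan-2-yl)methyl]octa-2,7-dienoate (furan endoperoxide) | CC1=CC2OOC1(O2)/C=C/[C@@](C)(O)C[C@H](O[Si](C)(C)C(C)(C)C)/C=C(\CB3OC(C)(C)C(C)(C)O3)C(=O)OCC | intermediate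
19 | ethyl (2E,4S,6S,7E,10Z)-4-[(tert-butyldimethylsilyl)oxy]-6-hydroxy-6,10-dimethyl-9,12-dioxo-2-[(4,4,5,5-tetramethyl-1,3,2-dioxaborolan-2-yl)methyl]dodeca-2,7,10-trienoate | O=C/C=C(/C)C(=O)/C=C/[C@@](C)(O)C[C@H](O[Si](C)(C)C(C)(C)C)/C=C(\CB1OC(C)(C)C(C)(C)O1)C(=O)OCC | intermediate
20 | ethyl 2-[(1S,2S,3Z,6E,8S,10S)-10-[(tert-butyldimethylsilyl)oxy]-8-hydroxy-4,8-dimethyl-5-oxo-2-[(4,4,5,5-tetramethyl-1,3,2-dioxaborolan-2-yl)oxy]cyclodeca-3,6-dien-1-yl]prop-2-enoate | CC1(C)OB(O[C@H]2/C=C(/C)C(=O)/C=C/[C@@](C)(O)C[C@H](O[Si](C)(C)C(C)(C)C)[C@H]2C(=C)C(=O)OCC)OC1(C)C | intermediate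
21 | (3aS,4S,6S,7E,10Z,11aS)-4-[(tert-butyldimethylsilyl)oxy]-6-hydroxy-6,10-dimethyl-3-methylidene-3a,4,5,6-tetrahydrocyclodeca[b]furan-2,9(3H,11aH)-dione | C=C1C(=O)O[C@H]2/C=C(/C)C(=O)/C=C/[C@@](C)(O)C[C@H](O[Si](C)(C)C(C)(C)C)[C@@H]12 | intermediate
22 | (3aR,4S,6S,7E,10Z,11aS)-4,6-dihydroxy-6,10-dimethyl-3-methylidene-3a,4,5,6-tetrahydrocyclodeca[b]furan-2,9(3H,11aH)-dione | C=C1C(=O)O[C@H]2/C=C(/C)C(=O)/C=C/[C@@](C)(O)C[C@H](O)[C@@H]12 | intermediate
23 | angelic acid, (2Z)-2-methylbut-2-enoic acid | C/C=C(/C)C(=O)O | starting material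
24 | (2Z)-2-methylbut-2-enoic 2,4,6-trichlorobenzoic anhydride | C/C=C(/C)C(=O)OC(=O)c1c(Cl)cc(Cl)cc1Cl | intermediate
25 | (3aR,4S,6S,7E,10Z,11aS)-6-hydroxy-6,10-dimethyl-3-methylidene-2,9-dioxo-2,3,3a,4,5,6,9,11a-octahydrocyclodeca[b]furan-4-yl (2Z)-2-methylbut-2-enoate | C=C1C(=O)O[C@H]2/C=C(/C)C(=O)/C=C/[C@@](C)(O)C[C@H](OC(=O)/C(C)=C\C)[C@@H]12 | intermediate
26 | (3aR,4S,6S,7E,9S,10Z,11aS)-6,9-dihydroxy-6,10-dimethyl-3-methylidene-2-oxo-2,3,3a,4,5,6,9,11a-octahydrocyclodeca[b]furan-4-yl (2Z)-2-methylbut-2-enoate | C=C1C(=O)O[C@H]2/C=C(/C)[C@@H](O)/C=C/[C@@](C)(O)C[C@H](OC(=O)/C(C)=C\C)[C@@H]12 | target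

**Step count and risk**
Total step count: 12. Longest linear sequence: 12 steps (1 to 26); 11, 15 and 23 enter as bought materials.

The three steps most likely to fail:

The first is step 1. The enantioselective aldol is unprecedented for this substrate, the amine may be lost by conjugate addition to the enedione, and a reversible aldol would erode the ee. The fallback sets out from 3 (made from 1 as in step 1) and comes back at 5. Aqueous Na2CO3 closes 3 to racemic 4-hydroxy-4-methylcyclopent-2-en-1-one F1. Reduction of F1 with (R)-2-methyl-CBS-oxazaborolidine and BH3·SMe2 fixes the new carbinol as S in both enantiomers, so the S enantiomer gives trans diol 5 and the R enantiomer gives cis (1R,4S)-1-methylcyclopent-2-ene-1,4-diol F2, which is removed by chromatography.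

The second is step 9. The ten-membered ring closure by allylboration has no direct precedent, the oxo-enal may isomerise or decompose before it is trapped, and the facial selectivity rests on a conformational argument. The fallback sets out from 16 and comes back at 21. Pd-catalysed coupling of 16 with (trimethylsilyl)methylzinc chloride gives the allylsilane ethyl (2Z,4S,6S,7E)-4-[(tert-butyldimethylsilyl)oxy]-6-hydroxy-6-methyl-8-(3-methylfuran-2-yl)-2-[(trimethylsilyl)methyl]octa-2,7-dienoate F3. NBS and NaHCO3 in aqueous acetone at −20 °C open the furan to the oxo-enal allylsilane ethyl (2Z,4S,6S,7E,10Z)-4-[(tert-butyldimethylsilyl)oxy]-6-hydroxy-6,10-dimethyl-9,12-dioxo-2-[(trimethylsilyl)methyl]dodeca-2,7,10-trienoate F4. A second equivalent of NBS in CH2Cl2 replaces silicon by bromine with allylic shift to give ethyl (4S,6S,7E,10Z)-3-bromo-4-[(tert-butyldimethylsilyl)oxy]-6-hydroxy-6,10-dimethyl-2-methylidene-9,12-dioxododeca-7,10-dienoate F5. CrCl2 in THF at high dilution (Nozaki–Hiyama–Kishi allylation) then closes the ring, and the hydroxy ester lactonises on acidic work-up to 21.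

The third is step 12. Both arms of the ketone are alkenyl, so the catalyst may discriminate poorly and the ring may impose its own bias. The fallback sets out from 25 and comes back at 26. Luche reduction (NaBH4, CeCl3·7H2O, MeOH, −78 °C) follows the bias of the ring. If it gives the 3R epimer (3aR,4S,6S,7E,9R,10Z,11aS)-6,9-dihydroxy-6,10-dimethyl-3-methylidene-2-oxo-2,3,3a,4,5,6,9,11a-octahydrocyclodeca[b]furan-4-yl (2Z)-2-methylbut-2-enoate F6, Mitsunobu inversion with chloroacetic acid (PPh3, DIAD) gives the 3S chloroacetate (3aR,4S,6S,7E,9S,10Z,11aS)-9-[(chloroacetyl)oxy]-6-hydroxy-6,10-dimethyl-3-methylidene-2-oxo-2,3,3a,4,5,6,9,11a-octahydrocyclodeca[b]furan-4-yl (2Z)-2-methylbut-2-enoate F7. Candida antarctica lipase B in moist MTBE then removes the chloroacetyl group selectively to give 26.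

**Further compounds**
F1 | step 1 | rac-4-hydroxy-4-methylcyclopent-2-en-1-one | O=C1C=CC(C)(O)C1
F2 | step 1 | (1R,4S)-1-methylcyclopent-2-ene-1,4-diol | O[C@@H]1C=C[C@](C)(O)C1
F3 | step 9 | ethyl (2Z,4S,6S,7E)-4-[(tert-butyldimethylsilyl)oxy]-6-hydroxy-6-methyl-8-(3-methylfuran-2-yl)-2-[(trimethylsilyl)methyl]octa-2,7-dienoate | Cc1ccoc1/C=C/[C@@](C)(O)C[C@H](O[Si](C)(C)C(C)(C)C)/C=C(\C[Si](C)(C)C)C(=O)OCC
F4 | step 9 | ethyl (2Z,4S,6S,7E,10Z)-4-[(tert-butyldimethylsilyl)oxy]-6-hydroxy-6,10-dimethyl-9,12-dioxo-2-[(trimethylsilyl)methyl]dodeca-2,7,10-trienoate | O=C/C=C(/C)C(=O)/C=C/[C@@](C)(O)C[C@H](O[Si](C)(C)C(C)(C)C)/C=C(\C[Si](C)(C)C)C(=O)OCC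
F5 | step 9 | ethyl (4S,6S,7E,10Z)-3-bromo-4-[(tert-butyldimethylsilyl)oxy]-6-hydroxy-6,10-dimethyl-2-methylidene-9,12-dioxododeca-7,10-dienoate | O=C/C=C(/C)C(=O)/C=C/[C@@](C)(O)C[C@H](O[Si](C)(C)C(C)(C)C)C(Br)C(=C)C(=O)OCC
F6 | step 12 | (3aR,4S,6S,7E,9R,10Z,11aS)-6,9-dihydroxy-6,10-dimethyl-3-methylidene-2-oxo-2,3,3a,4,5,6,9,11a-octahydrocyclodeca[b]furan-4-yl (2Z)-2-methylbut-2-enoate | C=C1C(=O)O[C@H]2/C=C(/C)[C@H](O)/C=C/[C@@](C)(O)C[C@H](OC(=O)/C(C)=C\C)[C@@H]12
F7 | step 12 | (3aR,4S,6S,7E,9S,10Z,11aS)-9-[(chloroacetyl)oxy]-6-hydroxy-6,10-dimethyl-3-methylidene-2-oxo-2,3,3a,4,5,6,9,11a-octahydrocyclodeca[b]furan-4-yl (2Z)-2-methylbut-2-enoate | C=C1C(=O)O[C@H]2/C=C(/C)[C@@H](OC(=O)CCl)/C=C/[C@@](C)(O)C[C@H](OC(=O)/C(C)=C\C)[C@@H]12
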